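**Retrosynthetic overview**

1. Target 18 ⇐ butenolide 14: C1 and the exocyclic methylene come last. Hydride adds 1,4 to the macrocycle-fused 17-nor butenolide at C1, anti to the C2–C3 bond (cis fusion); Mannich trapping at C15 and elimination follow.
2. 14 ⇐ 12: the γ-lactone (third ring) is closed by acrylate ring-closing metathesis onto a C1 exo-methylene.
3. 12 ⇐ 10: the 14-membered carbocycle (second ring) is closed by intramolecular Ni/Cr alkenyl bromide–enal coupling (C1–C2). C1 and C14 come from 2,3-dibromopropene, a two-carbon linchpin between the two oxidised ends of farnesol.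
4. 10 ⇐ 6: the epoxide (first ring) and C11, C12, C13 come from one Sharpless kinetic-resolution epoxidation.
5. 6 ⇐ (2E,6E)-farnesyl acetate 1 (C2–C13, both E-alkenes) + 4. The usual intramolecular 2-(alkoxycarbonyl)allylation that closes ring and lactone together is deliberately not used.

Convention and assumption: macrocyclic compounds carry cembrane numbering (ring C1–C14; C15, C16, C17 = lactone α-carbon, carbonyl carbon, exocyclic methylene; C18–C20 = methyls on C4, C8, C12). Linear compounds carry chain numbering. Farnesyl acetate is bought as the pure trans,trans isomer.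

**Route**

Step 1
Reactants: 1 (2E,6E)-farnesyl acetate
Product: 2 (2E,6E,10E)-12-hydroxy-3,7,11-trimethyldodeca-2,6,10-trien-1-yl acetate
Conditions: SeO2 (0.2 equiv), t-BuOOH (3 equiv), salicylic acid (0.1 equiv), CH2Cl2, 0 °C to rt
Reagents that add atoms: tert-butyl hydroperoxide, CC(C)(C)OO
Why: Catalytic SeO2 allylic oxidation (ene reaction then 2,3-sigmatropic shift) attacks only the (E)-methyl of the terminal, most electron-rich alkene, because the 2,3-alkene is deactivated by its allylic acetate.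

Step 2
Reactants: 2 (2E,6E,10E)-12-hydroxy-3,7,11-trimethyldodeca-2,6,10-trien-1-yl acetate
Product: 3 (2E,6E,10E)-3,7,11-trimethyl-12-oxododeca-2,6,10-trien-1-yl acetate
Conditions: MnO2 (20 equiv), CH2Cl2, rt
Reagents that add atoms: none
Why: MnO2 oxidation is selective for the allylic alcohol and gives the (E)-enal without alkene isomerisation.

Step 3
Reactants: 3 (2E,6E,10E)-3,7,11-trimethyl-12-oxododeca-2,6,10-trien-1-yl acetate; 4 2,3-dibromoprop-1-ene
Product: 6 rac-(2E,6E,10E)-14-bromo-12-hydroxy-3,7,11-trimethylpentadeca-2,6,10,14-tetraen-1-yl acetate, via 2-bromoallylindium dibromide 5 (not isolated)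
Conditions: In powder (1.5 equiv), THF/H2O (1:1), rt
Reagents that add atoms: none
Why: Aqueous indium Barbier allylation inserts only into the allylic C–Br bond of 4 and adds 1,2 to the enal, keeping the alkenyl bromide and the acetate; the new carbinol is racemic and is resolved in step 4.

Step 4
Reactants: 6 rac-(2E,6E,10E)-14-bromo-12-hydroxy-3,7,11-trimethylpentadeca-2,6,10,14-tetraen-1-yl acetate
Product: 7 (2E,6E)-9-[(2R,3R)-3-[(1R)-3-bromo-1-hydroxybut-3-en-1-yl]-3-methyloxiran-2-yl]-3,7-dimethylnona-2,6-dien-1-yl acetate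
Conditions: Ti(OiPr)4 (0.15 equiv), D-(−)-diisopropyl tartrate (0.2 equiv), t-BuOOH (0.6 equiv), 4 Å molecular sieves, CH2Cl2, −20 °C
Reagents that add atoms: tert-butyl hydroperoxide, CC(C)(C)OO
Why: In this Sharpless kinetic-resolution epoxidation the (12R)-alcohol is the fast enantiomer with the D-tartrate and gives the erythro epoxy alcohol on the tartrate-controlled face, which sets C11, C12 and C13 of the target in one step (at most 50 % yield; the slow (12S)-alcohol is recovered).

Step 5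
Reactants: 7 (2E,6E)-9-[(2R,3R)-3-[(1R)-3-bromo-1-hydroxybut-3-en-1-yl]-3-methyloxiran-2-yl]-3,7-dimethylnona-2,6-dien-1-yl acetate
Product: 8 (2E,6E)-9-[(2R,3S)-3-[(1R)-1-acetoxy-3-bromobut-3-en-1-yl]-3-methyloxiran-2-yl]-3,7-dimethylnona-2,6-dien-1-yl acetate
Conditions: Ac2O, pyridine, 4-(dimethylamino)pyridine (0.1 equiv), CH2Cl2, rt
Reagents that add atoms: acetic anhydride, CC(=O)OC(C)=O
Why: Nucleophile-catalysed acylation installs the C13 acetate of the target on the hindered secondary alcohol with retention.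

Step 6
Reactants: 8 (2E,6E)-9-[(2R,3S)-3-[(1R)-1-acetoxy-3-bromobut-3-en-1-yl]-3-methyloxiran-2-yl]-3,7-dimethylnona-2,6-dien-1-yl acetate
Product: 9 (1R)-3-bromo-1-[(2S,3R)-3-[(3E,7E)-9-hydroxy-3,7-dimethylnona-3,7-dien-1-yl]-2-methyloxiran-2-yl]but-3-en-1-yl acetate
Conditions: K2CO3 (0.3 equiv), MeOH, −10 °C, stopped at full conversion of the primary ester
Reagents that add atoms: none
Why: Base-catalysed transesterification (Zemplén-type methanolysis) is much faster at the unhindered primary allylic acetate than at the secondary acetate shielded by the fully substituted epoxide carbon.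

Step 7
Reactants: 9 (1R)-3-bromo-1-[(2S,3R)-3-[(3E,7E)-9-hydroxy-3,7-dimethylnona-3,7-dien-1-yl]-2-methyloxiran-2-yl]but-3-en-1-yl acetate
Product: 10 (1R)-3-bromo-1-[(2S,3R)-3-[(3E,7E)-3,7-dimethyl-9-oxonona-3,7-dien-1-yl]-2-methyloxiran-2-yl]but-3-en-1-yl acetate
Conditions: MnO2 (20 equiv), CH2Cl2, rt
Reagents that add atoms: none
Why: Neutral MnO2 oxidation of the allylic alcohol gives the (E)-enal and leaves epoxide, acetate and alkenyl bromide untouched.

Step 8
Reactants: 10 (1R)-3-bromo-1-[(2S,3R)-3-[(3E,7E)-3,7-dimethyl-9-oxonona-3,7-dien-1-yl]-2-methyloxiran-2-yl]but-3-en-1-yl acetate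
Product: 12 (2S,3E,7E,11R,12S,13R)-13-acetoxy-11,12-epoxy-16,17-dinorcembra-1(15),3,7-trien-2-ol, via alkenylchromium dichloride 11 (not isolated)
Conditions: CrCl2 (8 equiv), NiCl2 (0.1 equiv), DMSO/THF (3:1), 0.003 M by syringe pump, rt
Reagents that add atoms: none
Why: In this Nozaki–Hiyama–Kishi macrocyclisation zerovalent nickel inserts into the C–Br bond, transmetallation to trivalent chromium gives 11, and 11 adds 1,2 to the tethered enal at high dilution to close the 14-membered ring; C2 is formed without reagent control, so the (2S)-alcohol is separated from its epimer, which is used through the fallback.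

Step 9
Reactants: 12 (2S,3E,7E,11R,12S,13R)-13-acetoxy-11,12-epoxy-16,17-dinorcembra-1(15),3,7-trien-2-ol
Product: 13 (2S,3E,7E,11R,12S,13R)-13-acetoxy-11,12-epoxy-16,17-dinorcembra-1(15),3,7-trien-2-yl prop-2-enoate
Conditions: acrylic anhydride (2 equiv), iPr2NEt, 4-(dimethylamino)pyridine (0.2 equiv), CH2Cl2, 0 °C
Reagents that add atoms: acrylic anhydride, C=CC(=O)OC(=O)C=C
Why: Nucleophile-catalysed acylation of the bis-allylic alcohol proceeds with retention at C2 and brings in C15 and C16.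

Step 10
Reactants: 13 (2S,3E,7E,11R,12S,13R)-13-acetoxy-11,12-epoxy-16,17-dinorcembra-1(15),3,7-trien-2-yl prop-2-enoate
Product: 14 (2S,3E,7E,11R,12S,13R)-13-acetoxy-11,12-epoxy-17-norcembra-1(15),3,7-trien-16,2-olide
Conditions: second-generation Grubbs catalyst RuCl2(=CHPh)(PCy3)(H2IMes) (10 mol %), toluene, 0.005 M, 80 °C
Reagents that add atoms: none
Why: Ring-closing metathesis of the acrylate onto the terminal CH2 of the 1,1-disubstituted alkene forms the butenolide and expels the linchpin's spare carbon as ethene, while the trisubstituted 3,4- and 7,8-alkenes would have to place a fully substituted carbon next to ruthenium and stay intact.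

Step 11
Reactants: 14 (2S,3E,7E,11R,12S,13R)-13-acetoxy-11,12-epoxy-17-norcembra-1(15),3,7-trien-16,2-olide
Product: 16 (1S,2R,3E,7E,11R,12S,13R,15R)-13-acetoxy-17-(dimethylamino)-11,12-epoxycembra-3,7-dien-16,2-olide, via silyl ketene acetal 15 (not isolated)
Conditions: Cu(OAc)2 (5 mol %), 1,2-bis(diphenylphosphino)benzene (5 mol %), PhMe2SiH (2 equiv), toluene, 0 °C to rt; then CH2=NMe2+ I− (3 equiv), CH2Cl2, 0 °C to rt
Reagents that add atoms: N,N-dimethylmethyleneiminium iodide (Eschenmoser's salt), C=[N+](C)C.[I-]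
Why: Copper hydride 1,4-hydrosilylation delivers hydride to C1 from the butenolide face anti to the C2–C3 bond, the face not covered by the macrocyclic loop, which sets C1 with H-1 cis to H-2; the silyl ketene acetal then undergoes a Mukaiyama–Mannich reaction only at C15, so the acetate is never enolised.

Step 12
Reactants: 16 (1S,2R,3E,7E,11R,12S,13R,15R)-13-acetoxy-17-(dimethylamino)-11,12-epoxycembra-3,7-dien-16,2-olide
Product: 18 (1S,2S,3E,7E,11R,12S,13R)-13-acetoxy-11,12-epoxycembra-3,7,15(17)-trien-16,2-olide, via trimethylammonium iodide 17 (not isolated)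
Conditions: MeI (10 equiv), CH2Cl2, rt; then aq. NaHCO3, rt
Reagents that add atoms: none
Why: N-Methylation followed by E1cB (Hofmann-type) loss of trimethylamine unveils the α-methylene lactone under conditions too mild to touch C1, the epoxide or the acetate.

**Compound list**

1 | (2E,6E)-farnesyl acetate [(2E,6E)-3,7,11-trimethyldodeca-2,6,10-trien-1-yl acetate] | CC(=O)OC/C=C(\C)CC/C=C(\C)CCC=C(C)C | starting material
2 | (2E,6E,10E)-12-hydroxy-3,7,11-trimethyldodeca-2,6,10-trien-1-yl acetate | CC(=O)OC/C=C(\C)CC/C=C(\C)CC/C=C(\C)CO | intermediate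
3 | (2E,6E,10E)-3,7,11-trimethyl-12-oxododeca-2,6,10-trien-1-yl acetate | CC(=O)OC/C=C(\C)CC/C=C(\C)CC/C=C(\C)C=O | intermediate
4 | 2,3-dibromoprop-1-ene | C=C(Br)CBr | starting material
5 | (2-bromoprop-2-en-1-yl)indium dibromide | C=C(Br)C[In](Br)Br | intermediate
6 | rac-(2E,6E,10E)-14-bromo-12-hydroxy-3,7,11-trimethylpentadeca-2,6,10,14-tetraen-1-yl acetate (racemic at C12) | CC(=O)OC/C=C(\C)CC/C=C(\C)CC/C=C(\C)C(O)CC(Br)=C | intermediate
7 | (2E,6E)-9-[(2R,3R)-3-[(1R)-3-bromo-1-hydroxybut-3-en-1-yl]-3-methyloxiran-2-yl]-3,7-dimethylnona-2,6-dien-1-yl acetate | CC(=O)OC/C=C(\C)CC/C=C(\C)CC[C@H]1O[C@]1(C)[C@H](O)CC(Br)=C | intermediate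
8 | (2E,6E)-9-[(2R,3S)-3-[(1R)-1-acetoxy-3-bromobut-3-en-1-yl]-3-methyloxiran-2-yl]-3,7-dimethylnona-2,6-dien-1-yl acetate | CC(=O)OC/C=C(\C)CC/C=C(\C)CC[C@H]1O[C@]1(C)[C@H](OC(C)=O)CC(Br)=C | intermediate
9 | (1R)-3-bromo-1-[(2S,3R)-3-[(3E,7E)-9-hydroxy-3,7-dimethylnona-3,7-dien-1-yl]-2-methyloxiran-2-yl]but-3-en-1-yl acetate | OC/C=C(\C)CC/C=C(\C)CC[C@H]1O[C@]1(C)[C@H](OC(C)=O)CC(Br)=C | intermediate
10 | (1R)-3-bromo-1-[(2S,3R)-3-[(3E,7E)-3,7-dimethyl-9-oxonona-3,7-dien-1-yl]-2-methyloxiran-2-yl]but-3-en-1-yl acetate | O=C/C=C(\C)CC/C=C(\C)CC[C@H]1O[C@]1(C)[C@H](OC(C)=O)CC(Br)=C | intermediate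
11 | alkenylchromium dichloride of 10 (C–Br replaced by C–CrCl2) | O=C/C=C(\C)CC/C=C(\C)CC[C@H]1O[C@]1(C)[C@H](OC(C)=O)CC(=C)[Cr](Cl)Cl | intermediate
12 | (2S,3E,7E,11R,12S,13R)-13-acetoxy-11,12-epoxy-16,17-dinorcembra-1(15),3,7-trien-2-ol | O[C@H]1/C=C(\C)CC/C=C(\C)CC[C@H]2O[C@]2(C)[C@H](OC(C)=O)CC1=C | intermediate
13 | (2S,3E,7E,11R,12S,13R)-13-acetoxy-11,12-epoxy-16,17-dinorcembra-1(15),3,7-trien-2-yl prop-2-enoate | C=CC(=O)O[C@H]1/C=C(\C)CC/C=C(\C)CC[C@H]2O[C@]2(C)[C@H](OC(C)=O)CC1=C | intermediate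
14 | (2S,3E,7E,11R,12S,13R)-13-acetoxy-11,12-epoxy-17-norcembra-1(15),3,7-trien-16,2-olide | O=C1O[C@H]2/C=C(\C)CC/C=C(\C)CC[C@H]3O[C@]3(C)[C@H](OC(C)=O)CC2=C1 | intermediate
15 | (1S,2R,3E,7E,11R,12S,13R)-13-acetoxy-16-[dimethyl(phenyl)silyloxy]-2,16:11,12-diepoxy-17-norcembra-3,7,15-triene (silyl ketene acetal) | C1=C(O[Si](C)(C)c4ccccc4)O[C@H]2/C=C(\C)CC/C=C(\C)CC[C@H]3O[C@]3(C)[C@H](OC(C)=O)C[C@@H]12 | intermediate
16 | (1S,2R,3E,7E,11R,12S,13R,15R)-13-acetoxy-17-(dimethylamino)-11,12-epoxycembra-3,7-dien-16,2-olide (C15 configuration inconsequential) | CN(C)C[C@@H]1C(=O)O[C@H]2/C=C(\C)CC/C=C(\C)CC[C@H]3O[C@]3(C)[C@H](OC(C)=O)C[C@@H]12 | intermediate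
17 | (1S,2R,3E,7E,11R,12S,13R,15R)-13-acetoxy-11,12-epoxy-17-(trimethylammonio)cembra-3,7-dien-16,2-olide iodide | C[N+](C)(C)C[C@@H]1C(=O)O[C@H]2/C=C(\C)CC/C=C(\C)CC[C@H]3O[C@]3(C)[C@H](OC(C)=O)C[C@@H]12.[I-] | intermediate
18 | (1S,2S,3E,7E,11R,12S,13R)-13-acetoxy-11,12-epoxycembra-3,7,15(17)-trien-16,2-olide (CNP0146076.4) | C=C1C(=O)O[C@H]2/C=C(\C)CC/C=C(\C)CC[C@H]3O[C@]3(C)[C@H](OC(C)=O)C[C@@H]12 | target

**Step count and risks**

Total step count: 12. Longest linear sequence: 12 steps (from 1; 4 and all other reagents are purchased).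

The three steps most likely to fail:

Step 8 (Ni/Cr macrocyclisation). Ring closure competes with oligomerisation, and C2 is formed without reagent control, so the wrong epimer may be the main product. Fallback: the (2R)-epimeric alcohol F1, formed from 10 in the same cyclisation and separated by chromatography, is esterified with acrylic acid under Mitsunobu conditions (PPh3, diisopropyl azodicarboxylate, toluene, 0 °C). SN2 inversion at C2 gives acrylate 13, so both epimers converge. The fallback sets out from 10 and comes back at 13.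

Step 10 (ring-closing metathesis). The catalyst may fail to load on the electron-poor acrylate next to a hindered 1,1-disubstituted alkene. Fallback by relay: 12 is esterified with (2E)-octa-2,7-dienoic acid (N,N'-dicyclohexylcarbodiimide, 4-(dimethylamino)pyridine, CH2Cl2) to give the octa-2,7-dienoate ester F2. The ruthenium carbene then loads on the unhindered terminal alkene, expels cyclopentene, and arrives as the ester-bound alkylidene beside the exo-methylene, where it closes to 14. The fallback sets out from 12 and comes back at 14.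

Step 11 (hydrosilylation and Mannich trapping). The hindered ketene acetal may protonate instead of adding to the iminium salt. Fallback with C17 brought in by the ester and an SN2′ reduction in place of the Mannich reaction: 12 is esterified with 2-(acetoxymethyl)acrylic acid (N,N'-dicyclohexylcarbodiimide, 4-(dimethylamino)pyridine) to give the 2-(acetoxymethyl)acrylate ester F3. Ring-closing metathesis (second-generation Hoveyda–Grubbs catalyst RuCl2(=CH-C6H4-2-OiPr)(H2IMes), toluene, 100 °C) gives the 17-acetoxy butenolide F4. Copper hydride conjugate reduction (Cu(OAc)2, 1,2-bis(diphenylphosphino)benzene, PhMe2SiH, toluene) adds hydride to C1 from the same open face, and the copper enolate expels the C17 acetate to give 18 directly. The fallback sets out from 12 and comes back at 18.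

Further compounds
F1 | step 8 | (2R,3E,7E,11R,12S,13R)-13-acetoxy-11,12-epoxy-16,17-dinorcembra-1(15),3,7-trien-2-ol | O[C@@H]1/C=C(\C)CC/C=C(\C)CC[C@H]2O[C@]2(C)[C@H](OC(C)=O)CC1=C
F2 | step 10 | (2S,3E,7E,11R,12S,13R)-13-acetoxy-11,12-epoxy-16,17-dinorcembra-1(15),3,7-trien-2-yl (2E)-octa-2,7-dienoate | C=CCCC/C=C/C(=O)O[C@H]1/C=C(\C)CC/C=C(\C)CC[C@H]2O[C@]2(C)[C@H](OC(C)=O)CC1=C
F3 | step 11 | (2S,3E,7E,11R,12S,13R)-13-acetoxy-11,12-epoxy-16,17-dinorcembra-1(15),3,7-trien-2-yl 2-(acetoxymethyl)prop-2-enoate | CC(=O)OCC(=C)C(=O)O[C@H]1/C=C(\C)CC/C=C(\C)CC[C@H]2O[C@]2(C)[C@H](OC(C)=O)CC1=C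
F4 | step 11 | (2S,3E,7E,11R,12S,13R)-13,17-diacetoxy-11,12-epoxycembra-1(15),3,7-trien-16,2-olide | O=C1O[C@H]2/C=C(\C)CC/C=C(\C)CC[C@H]3O[C@]3(C)[C@H](OC(C)=O)CC2=C1COC(C)=O
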